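The quinone ring (C1 and C4 carbonyls, C2 and C5 hydroxyls, C3 methyl, C6 pentadecyl) carries oxygen at C2 and C4 on either side of the C3 methyl, with the pentadecyl chain para to it: a 2-methyl-5-alkylresorcinol awaiting oxidation at C1 and C5. The route therefore cuts ring bond C1–C6 and unfolds the ring into a linear 4-methyl-3,5,7-triketo ester with the C15 chain on the terminal ketone. One base-mediated aldol condensation closes the only ring and fixes the whole substitution pattern. The ester that activated the nucleophilic carbon is then removed as CO2, and the two missing oxygens are added by quinone chemistry.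

Key step: step 4

Remark: 6, 7 and 8 are tautomeric mixtures; each is listed as one tautomer (7 as its hydrogen-bonded (Z)-5-enol), and the labile or transient sp3 centres of 6 and 8 are racemic.

Step 1
Reactants: 1 hexadecanoyl chloride; 2 N,O-dimethylhydroxylamine hydrochloride
Product: 3 N-methoxy-N-methylhexadecanamide
Conditions: Et3N (2.2 equiv), CH2Cl2, 0 °C to rt
Reagents that add atoms: none
Why: Schotten–Baumann-type N-acylation of the free hydroxylamine by the acid chloride is fast and irreversible, and the Weinreb amide formed is an acyl donor that can deliver the C16 unit once only.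

Step 2
Reactants: 4 methyl 3-oxopentanoate; 5 N-methoxy-N-methylacetamide
Product: 6 methyl 4-methyl-3,5-dioxohexanoate
Conditions: LiN(iPr)2 (2.2 equiv), THF, −78 to 0 °C; then 5, −78 to 0 °C; cold 1 M HCl
Reagents that add atoms: none
Why: In this γ-acylation of a β-keto ester dianion (Claisen-type C-acylation, Weinreb ketone synthesis) the second deprotonation puts the reactive carbanion on C4, and the chelated tetrahedral adduct of the amide persists until work-up, so the acidic 1,3-diketone is never present to quench unreacted dianion or to be acylated twice.

Step 3
Reactants: 6 methyl 4-methyl-3,5-dioxohexanoate; 3 N-methoxy-N-methylhexadecanamide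
Product: 7 methyl (4Z)-5-hydroxy-4-methyl-3,7-dioxodocos-4-enoate (enol form of methyl 4-methyl-3,5,7-trioxodocosanoate)
Conditions: LiN(iPr)2 (3.3 equiv), THF, −78 to 0 °C; then 3 (0.8 equiv), −78 to 0 °C; cold 1 M HCl to pH 4, extract, use crude
Reagents that add atoms: none
Why: In this terminal acylation of a 3,5-diketo ester trianion (polyanion Claisen-type acylation with a Weinreb amide) the C6 methyl is the only acidic site left once C2 and C4 are ionized, so the last-formed and most basic carbanion can only be C6, and the stable lithium chelate of the amide adduct stops the reaction at the ketone.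

Step 4
Reactants: 7 methyl (4Z)-5-hydroxy-4-methyl-3,7-dioxodocos-4-enoate
Product: 9 methyl 2,4-dihydroxy-3-methyl-6-pentadecylbenzoate, via cyclic aldol adduct 8 (not isolated)
Conditions: KOH (1 M in H2O, 3 equiv), THF, 0 °C to rt, N2; then 1 M HCl, 0 °C
Reagents that add atoms: none
Why: Hydroxide reversibly deprotonates the doubly activated C2 methylene (ester plus C3 ketone) and this enolate adds to the C7 ketone to give the cyclic aldol adduct 8, which eliminates water and enolizes to the benzene ring, so that aromatization makes the sequence irreversible. The closest known reaction type is the base-mediated aldol cyclization of 3,5,7-triketo esters and acids to β-resorcylates, the laboratory counterpart of polyketide aromatization. The ring closes in a 6-(enolexo)-exo-trig mode that joins C2 to C7 and becomes ring bond C1–C6 of the quinone. No stereocentre is created in 9, since the carbinol carbon of 8 is racemic and is erased on dehydration; the chelated (Z)-5-enol drawn for 7 holds C3 and C6 trans across C4=C5 and therefore reacts through its keto or enolate form, in which the C4–C5 bond rotates freely. The step needs aldol closure in preference to Claisen closure (C6 onto the ester carbon), to aldol attack of the singly activated C8 on C3 and to O-cyclization to pyranones. The substrate secures this because C2 is the only doubly activated carbon that reaches a ketone through a six-membered transition state and the ester is a poor electrophile unless a chelating cation activates it, which potassium in water does not, while cold, brief work-up avoids the acid-promoted pyranone pathways.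

Step 5
Reactants: 9 methyl 2,4-dihydroxy-3-methyl-6-pentadecylbenzoate
Product: 11 2-methyl-5-pentadecylbenzene-1,3-diol, via resorcylic acid 10 (not isolated)
Conditions: KOH (excess), H2O/EtOH, reflux, N2; then 6 M HCl, 80 °C
Reagents that add atoms: none
Why: Forcing saponification of the hindered salicylate-type ester followed by protodecarboxylation of the β-resorcylic acid, which is ipso-protonated easily because both hydroxyls are ortho or para to the carboxyl-bearing carbon, is the standard way from resorcylates to alkylresorcinols.

Step 6
Reactants: 11 2-methyl-5-pentadecylbenzene-1,3-diol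
Product: 12 2-hydroxy-3-methyl-6-pentadecylcyclohexa-2,5-diene-1,4-dione
Conditions: K2NO(SO3)2 (2.5 equiv), KH2PO4, H2O/acetone, 0 °C to rt
Reagents that add atoms: dipotassium nitrosodisulfonate, [K+].[K+].[O]N(S(=O)(=O)[O-])S(=O)(=O)[O-]
Why: In this Teuber oxidation one equivalent of the nitroxyl radical removes the phenolic hydrogen and a second delivers its oxygen to the free carbon para to that hydroxyl, and because the resorcinol is symmetric with its C2 blocked by methyl, attack at C4 or C6 gives the same 2-hydroxy-1,4-quinone.

Step 7
Reactants: 12 2-hydroxy-3-methyl-6-pentadecylcyclohexa-2,5-diene-1,4-dione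
Product: 14 3-methyl-6-pentadecylbenzene-1,2,4,5-tetrayl tetraacetate, via quinone acetate 13 (not isolated)
Conditions: Ac2O, H2SO4 (conc., cat.), rt to 45 °C; then ice–water
Reagents that add atoms: acetic anhydride, CC(=O)OC(C)=O
Why: In this Thiele–Winter acetoxylation the acidic hydroxyl is acetylated first (13), acid-promoted conjugate addition of acetate then occurs at C5, the only unsubstituted ring carbon and the β-position of the C1 enone, and enolization with exhaustive acetylation traps the hydroquinone as the tetraacetate, as in the classical route from alkylhydroxyquinones to 2,5-dihydroxyquinones.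

Step 8
Reactants: 14 3-methyl-6-pentadecylbenzene-1,2,4,5-tetrayl tetraacetate
Product: 16 2,5-dihydroxy-3-methyl-6-pentadecylcyclohexa-2,5-diene-1,4-dione, via tetrol 15 (not isolated)
Conditions: NaOH (2 M in H2O), MeOH, air, 0 °C to rt; then 2 M HCl
Reagents that add atoms: none
Why: Saponification of the four aryl acetates gives the very electron-rich 1,2,4,5-tetrol 15, whose anion is dehydrogenated at once by atmospheric oxygen (hydroquinone autoxidation) to the 2,5-dihydroxy-1,4-benzoquinone, which is stable in base as its dianion and is released on acidification.

Compound list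

1 | hexadecanoyl chloride | CCCCCCCCCCCCCCCC(=O)Cl | starting material
2 | N,O-dimethylhydroxylamine hydrochloride | CNOC.Cl | starting material
3 | N-methoxy-N-methylhexadecanamide | CCCCCCCCCCCCCCCC(=O)N(C)OC | intermediate
4 | methyl 3-oxopentanoate | CCC(=O)CC(=O)OC | starting material
5 | N-methoxy-N-methylacetamide | CC(=O)N(C)OC | starting material
6 | methyl 4-methyl-3,5-dioxohexanoate (keto form; C4 racemic and labile) | COC(=O)CC(=O)C(C)C(C)=O | intermediate
7 | methyl (4Z)-5-hydroxy-4-methyl-3,7-dioxodocos-4-enoate, the chelated enol of methyl 4-methyl-3,5,7-trioxodocosanoate | COC(=O)CC(=O)/C(C)=C(\O)CC(=O)CCCCCCCCCCCCCCC | intermediate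
8 | methyl 2,4,6-trihydroxy-3-methyl-6-pentadecylcyclohexa-1,3-diene-1-carboxylate (cyclic aldol adduct drawn as its dienol; racemic at C6; not isolated) | COC(=O)C1=C(O)C(C)=C(O)CC1(O)CCCCCCCCCCCCCCC | intermediate
9 | methyl 2,4-dihydroxy-3-methyl-6-pentadecylbenzoate | COC(=O)c1c(O)c(C)c(O)cc1CCCCCCCCCCCCCCC | intermediate
10 | 2,4-dihydroxy-3-methyl-6-pentadecylbenzoic acid (not isolated) | OC(=O)c1c(O)c(C)c(O)cc1CCCCCCCCCCCCCCC | intermediate
11 | 2-methyl-5-pentadecylbenzene-1,3-diol | Cc1c(O)cc(CCCCCCCCCCCCCCC)cc1O | intermediate
12 | 2-hydroxy-3-methyl-6-pentadecylcyclohexa-2,5-diene-1,4-dione | CCCCCCCCCCCCCCCC1=CC(=O)C(C)=C(O)C1=O | intermediate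
13 | 2-methyl-3,6-dioxo-5-pentadecylcyclohexa-1,4-dien-1-yl acetate (not isolated) | CCCCCCCCCCCCCCCC1=CC(=O)C(C)=C(OC(C)=O)C1=O | intermediate
14 | 3-methyl-6-pentadecylbenzene-1,2,4,5-tetrayl tetraacetate | CCCCCCCCCCCCCCCc1c(OC(C)=O)c(OC(C)=O)c(C)c(OC(C)=O)c1OC(C)=O | intermediate
15 | 3-methyl-6-pentadecylbenzene-1,2,4,5-tetrol (not isolated) | CCCCCCCCCCCCCCCc1c(O)c(O)c(C)c(O)c1O | intermediate
16 | 2,5-dihydroxy-3-methyl-6-pentadecylcyclohexa-2,5-diene-1,4-dione (no stereocentre) | CCCCCCCCCCCCCCCC1=C(O)C(=O)C(C)=C(O)C1=O | target

Total step count: 8. Longest linear sequence: 7 steps (4 to 16, steps 2 to 8); step 1 is a one-step branch.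

Steps most likely to fail

Step 4. The ring may close through the wrong carbon–carbonyl pair (C6 onto the ester carbon), hydroxide may cleave the 1,3-dicarbonyl units by retro-Claisen reaction before the ring forms, or O-cyclization to pyranones may occur on acidification. The fallback sets out from 7 and comes back at 9. Crude 7 would be cyclodehydrated with acid (CF3CO2H in CH2Cl2, or cold concentrated H2SO4), the usual closure of 1,3,5-triketones, to methyl 2-(3-methyl-4-oxo-6-pentadecyl-4H-pyran-2-yl)acetate F1, a stable 4-pyranone in which the polyketone is masked and which can be purified. Aqueous-methanolic KOH should then add to the pyranone, reopen it to the enolate of 7 at low stationary concentration and lead through the same aldol aromatization to 9, in line with the known base-induced ring opening of 4-pyranones to 1,3,5-triketone enolates.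

Step 3. The third deprotonation of the crowded 4-methyl dienolate may stay incomplete, or proton transfer from the α-CH2 of 3 to the terminal carbanion may take the place of C-acylation. The fallback sets out from 6 (and uses 3) and comes back at 10. Compound 6 would be lactonized (DBU, toluene, warm), as is usual for 3,5-diketo esters, to 4-hydroxy-5,6-dimethyl-2H-pyran-2-one F2. Its dianion (LiN(iPr)2, 2.2 equiv, THF, −78 °C), which carries the second charge on the C6 methyl group, would be acylated by 3 to 4-hydroxy-5-methyl-6-(2-oxoheptadecyl)-2H-pyran-2-one F3, the known side-chain acylation of 4-hydroxy-6-methylpyranone dianions. Hot aqueous KOH should open the lactone to the triketo carboxylate, which cannot close in the Claisen sense and should give 10 by the same C2–C7 aldol bond formation. Acidification and warming as in the second half of step 5 then lead to 11. A trianion is thus replaced by a dianion.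

Step 7. Conjugate addition at the flanked C5 position may be slow, so that sulfonation or acid-induced decomposition of the quinone overtakes it. The fallback sets out from 12 and comes back at 16. The vinylogous acid 12 would be etherified (MeOH, H2SO4 cat.) to 2-methoxy-3-methyl-6-pentadecylcyclohexa-2,5-diene-1,4-dione F4. Excess MeNH2 in EtOH under air should replace the methoxy group by addition–elimination and add oxidatively at C5, giving 3-methyl-2,5-bis(methylamino)-6-pentadecylcyclohexa-2,5-diene-1,4-dione F5. Hydrolysis of the two vinylogous amides (aqueous H2SO4, AcOH, reflux) should give 16, a known way from quinones to 2,5-dihydroxyquinones.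

Further compounds

F1 | step 4 | methyl 2-(3-methyl-4-oxo-6-pentadecyl-4H-pyran-2-yl)acetate | COC(=O)CC1=C(C)C(=O)C=C(CCCCCCCCCCCCCCC)O1
F2 | step 3 | 4-hydroxy-5,6-dimethyl-2H-pyran-2-one | CC1=C(C)C(O)=CC(=O)O1
F3 | step 3 | 4-hydroxy-5-methyl-6-(2-oxoheptadecyl)-2H-pyran-2-one | CCCCCCCCCCCCCCCC(=O)CC1=C(C)C(O)=CC(=O)O1
F4 | step 7 | 2-methoxy-3-methyl-6-pentadecylcyclohexa-2,5-diene-1,4-dione | CCCCCCCCCCCCCCCC1=CC(=O)C(C)=C(OC)C1=O
F5 | step 7 | 3-methyl-2,5-bis(methylamino)-6-pentadecylcyclohexa-2,5-diene-1,4-dione | CCCCCCCCCCCCCCCC1=C(NC)C(=O)C(C)=C(NC)C1=O
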